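Read as percent of the charge, the eta run looks slower than the gamma run, 6.2% against 20.9% at 90.0 s, and that reading is a pitfall.

| setting | gamma | eta | south-west | east |
|---|---|---|---|---|
| solid substrate | 0.74 M | 2.5 M | 0.50 M | 2.0 M |
| remark | run made earlier | run made earlier |  |  |
| time |  |  | 3.0 min | 3.0 min |

| run | time / s | target / % |
|---|---|---|
| gamma | 12.0 | 1.4 |
| gamma | 30.0 | 4.6 |
| gamma | 60.0 | 12.5 |
| gamma | 90.0 | 20.9 |
| eta | 12.0 | 0.1 |
| eta | 30.0 | 1.6 |
| eta | 60.0 | 3.8 |
| eta | 90.0 | 6.2 |

(standard deviation of a reading: 0.3 percentage points)

- solid, in amounts per volume of the solution: solid substrate
- at the start none of the solid substrate is in solution
- what has only dissolved of solid substrate counts as not reacted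

- the flask that ends with the higher amount of target, in percent of the solid substrate charged, or "neither" when 2 percentage points or less lies between them (south-west / east / neither)
- final target, as a percentage of the solid substrate charged, in south-west
- final target, as a percentage of the solid substrate charged, in east

Percent times charge gives target per litre, here called the molar yield. At 90.0 s it reads 0.155 M in the gamma run and 0.155 M in the eta run, although the eta charge is 3.38 times the gamma charge. In these two runs the molar yield therefore follows one curve whatever the charge, a zero-order stretch, and its slope over the last interval of the gamma run reads 0.00207 M/s.

My own reckoning joins two extremes. At the upper end the slope runs on unchanged to 3.0 min, which gives 0.341 M. At the lower end target stops growing at the molar yield of 90.0 s. Divided by the charges, south-west lies between 30.9% and 68.2%, and east between 7.73% and 17.1%. Both extremes assume that target, once made, stays. The east charge is larger than the upper amount, so east should sit near its upper end. South-west's lower end stands above east's upper end, so south-west should end higher.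

The forecast gives south-west, with 65% in south-west and 17.5% in east, on this ground: “So the reaction runs through a saturated solution, and its rate does not depend on how much solid is present.” Its south-west value stands near the top of my band, whereas I commit to the band alone.

South-west ended at 29.6% and east at 14.0%, so south-west holds more.

    target → over-reaction product (k = 0.0119 /s)
    solid substrate ⇌ starting material, rate k2*(cs2 - [starting material]) while solid is left; crystals form when [starting material] > cs2 (solubility = 0.730 M, k = 0.0133 /s)
    starting material → target (k = 0.0105 /s)

South-west's target stood at 29.7% after 1.50 min and 29.6% after 3.00 min, while its over-reaction product rose from 14.1% to 48.6%. The molar yield 0.155 M over south-west's charge gives 30.9%, beside that first reading. East's end is a molar yield of 0.280 M. A neighbour flask charged with 1.2 M still held 17.0% as solid at 3.00 min. Dividing east's molar yield by that charge gives 23.4%, and the neighbour gave 23.4%.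

The readings are calculated with made-up constants, and the scatter is random.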